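**Assumption:** compounds 1, 2 and 16 are taken as catalogue compounds; a metal alkoxide or enolate salt that is only protonated on work-up to the isolated product of its own step is not numbered separately.

**Retrosynthetic overview**
1. C6–C7 (Stille): target ⇐ (Z)-enol triflate of the ring C8-formyl ketone + (Z)-alkenylstannane carrying C1–C6; both Z geometries are fixed before coupling and transferred with retention.
2. Triflate ⇐ chelation-controlled O-triflation ⇐ C-formylation of the TES-protected (S)-2-chloro-4-hydroxy-4-[(Z)-octenyl]cyclopentenone.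
3. α-Chloro enone ⇐ nucleophilic epoxidation, then HCl opening and dehydration, of (S)-4-hydroxy-4-[(Z)-octenyl]cyclopent-2-enone ⇐ desilylation and allylic oxidation.
4. C12–C13 bond and the only stereocentre ⇐ anti-selective 1,2-addition of the oct-2-ynylzinc reagent to commercial (R)-4-silyloxycyclopentenone, then cis-semihydrogenation (14Z).
5. Ring order: no ring is built; the cyclopentene is bought with the starting enone (only a transient epoxide is made and opened).

**Route**

Step 1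
Reactants: 1 (4R)-4-[(tert-butyldimethylsilyl)oxy]cyclopent-2-en-1-one; 2 1-bromooct-2-yne
Product: 4 (1S,4R)-4-[(tert-butyldimethylsilyl)oxy]-1-(oct-2-yn-1-yl)cyclopent-2-en-1-ol, via allenylzinc bromide 3 (not isolated)
Conditions: Zn dust, THF, 0 °C (2 → 3); then 1, −78 → 0 °C; sat. aq. NH4Cl; chromatography
Reagents that add atoms: none
Why: Zinc-mediated (Barbier-type) propargylation in which the allenylzinc form attacks the ketone 1,2 through its unsubstituted CH2 terminus (cyclic SE2' transition state, homopropargyl carbinol) on the face anti to the C4 silyloxy group, setting the tertiary carbinol (later C12) with OH cis to OTBS; the minor diastereomer is removed on silica.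

Step 2
Reactants: 4 (1S,4R)-4-[(tert-butyldimethylsilyl)oxy]-1-(oct-2-yn-1-yl)cyclopent-2-en-1-ol
Product: 5 (1S,4R)-4-[(tert-butyldimethylsilyl)oxy]-1-[(2Z)-oct-2-en-1-yl]cyclopent-2-en-1-ol
Conditions: H2 (1 atm), Pd/CaCO3 poisoned with Pb(OAc)2, quinoline, EtOAc, rt
Reagents that add atoms: none
Why: Lindlar-type syn semihydrogenation of the internal alkyne on poisoned Pd gives the (Z)-alkene (later 14Z) and leaves the ring alkene untouched.

Step 3
Reactants: 5 (1S,4R)-4-[(tert-butyldimethylsilyl)oxy]-1-[(2Z)-oct-2-en-1-yl]cyclopent-2-en-1-ol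
Product: 6 (1S,4R)-1-[(2Z)-oct-2-en-1-yl]cyclopent-2-ene-1,4-diol
Conditions: Bu4NF, THF, 0 °C → rt; aq. NH4Cl
Reagents that add atoms: none
Why: Fluoride-driven desilylation (strong Si–F bond) frees the secondary allylic alcohol without touching the tertiary carbinol centre.

Step 4
Reactants: 6 (1S,4R)-1-[(2Z)-oct-2-en-1-yl]cyclopent-2-ene-1,4-diol
Product: 7 (4S)-4-hydroxy-4-[(2Z)-oct-2-en-1-yl]cyclopent-2-en-1-one
Conditions: MnO2 (activated, excess), CH2Cl2, rt
Reagents that add atoms: none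
Why: Chemoselective MnO2 allylic oxidation converts only the secondary allylic alcohol (the tertiary one cannot be oxidised) into the enone and removes the now superfluous C4 stereocentre of 1.

Step 5
Reactants: 7 (4S)-4-hydroxy-4-[(2Z)-oct-2-en-1-yl]cyclopent-2-en-1-one
Product: 8 (1S,4S,5R)-4-hydroxy-4-[(2Z)-oct-2-en-1-yl]-6-oxabicyclo[3.1.0]hexan-2-one
Conditions: 30% aq. H2O2, NaOH (cat.), MeOH, −10 → 0 °C
Reagents that add atoms: hydrogen peroxide (OO)
Why: Weitz–Scheffer nucleophilic epoxidation touches only the electron-poor enone C=C (not the isolated Z-alkene) and is expected on the face cis to the small hydroxyl; both epoxide centres are erased in step 6.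

Step 6
Reactants: 8 (1S,4S,5R)-4-hydroxy-4-[(2Z)-oct-2-en-1-yl]-6-oxabicyclo[3.1.0]hexan-2-one
Product: 10 (4S)-2-chloro-4-hydroxy-4-[(2Z)-oct-2-en-1-yl]cyclopent-2-en-1-one, via chlorohydrin 9 (not isolated)
Conditions: conc. aq. HCl, THF, 0 °C → rt
Reagents that add atoms: hydrogen chloride (Cl)
Why: Acid-promoted SN2 opening of the epoxy ketone by chloride at the carbonyl-activated α-carbon, then β-elimination of water from the chlorohydrin, gives the α-chloro enone; the tertiary centre is not involved.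

Step 7
Reactants: 10 (4S)-2-chloro-4-hydroxy-4-[(2Z)-oct-2-en-1-yl]cyclopent-2-en-1-one
Product: 11 (4S)-2-chloro-4-[(2Z)-oct-2-en-1-yl]-4-[(triethylsilyl)oxy]cyclopent-2-en-1-one
Conditions: Et3SiOTf, 2,6-lutidine, CH2Cl2, −78 → 0 °C
Reagents that add atoms: triethylsilyl trifluoromethanesulfonate (CC[Si](CC)(CC)OS(=O)(=O)C(F)(F)F)
Why: Silylation of the hindered tertiary alcohol with the silyl triflate blocks retro-aldol and alkoxide side reactions in the enolate steps.

Step 8
Reactants: 11 (4S)-2-chloro-4-[(2Z)-oct-2-en-1-yl]-4-[(triethylsilyl)oxy]cyclopent-2-en-1-one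
Product: 13 (4R,5Z)-2-chloro-5-(hydroxymethylidene)-4-[(2Z)-oct-2-en-1-yl]-4-[(triethylsilyl)oxy]cyclopent-2-en-1-one, via lithium dienolate 12 (not isolated)
Conditions: LiN(SiMe3)2 (1.1 equiv), THF, −78 °C; CF3CH2OCHO, −78 → −40 °C; cold 0.5 M aq. HCl
Reagents that add atoms: 2,2,2-trifluoroethyl formate (O=COCC(F)(F)F)
Why: Claisen-type C-formylation of the only possible enolate (β-loss of the silyloxy group would give an antiaromatic cyclopentadienone) gives the enolised β-keto aldehyde; the C4 descriptor changes from S to R only because C5 becomes sp2, not by inversion.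

Step 9
Reactants: 13 (4R,5Z)-2-chloro-5-(hydroxymethylidene)-4-[(2Z)-oct-2-en-1-yl]-4-[(triethylsilyl)oxy]cyclopent-2-en-1-one
Product: 15 (4R,5Z)-2-chloro-4-[(2Z)-oct-2-en-1-yl]-4-[(triethylsilyl)oxy]-5-{[(trifluoromethanesulfonyl)oxy]methylidene}cyclopent-2-en-1-one, via lithium chelate 14 (not isolated)
Conditions: LiN(SiMe3)2 (1.05 equiv), Et2O, −78 °C; (CF3SO2)2O, −78 °C; used at once
Reagents that add atoms: trifluoromethanesulfonic anhydride (O=S(=O)(OS(=O)(=O)C(F)(F)F)C(F)(F)F)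
Why: O-Sulfonylation of the lithium-chelated, U-shaped β-keto aldehyde enolate at the exocyclic (formyl-derived) oxygen locks the (Z)-enol triflate, OTf syn to the ring carbonyl.

Step 10
Reactants: 16 methyl hex-5-ynoate
Product: 17 methyl 6-(tributylstannyl)hex-5-ynoate
Conditions: Bu3SnOMe, ZnBr2 (5 mol %), THF, rt
Reagents that add atoms: tributyltin methoxide (CCCC[Sn](CCCC)(CCCC)OC)
Why: ZnBr2-catalysed C–H stannylation of the terminal alkyne by the tin alkoxide with loss of methanol; methoxide cannot scramble the methyl ester.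

Step 11
Reactants: 17 methyl 6-(tributylstannyl)hex-5-ynoate
Product: 19 methyl (5Z)-6-(tributylstannyl)hex-5-enoate, via alkenylzirconocene chloride 18 (not isolated)
Conditions: Cp2Zr(H)Cl (1.2 equiv), THF, rt; then H2O
Reagents that add atoms: none
Why: Hydrozirconation (syn addition of Zr–H, Zr to the tin-bearing carbon) followed by stereoretentive protonolysis of the C–Zr bond gives the (Z)-alkenylstannane.

Step 12
Reactants: 15 (4R,5Z)-2-chloro-4-[(2Z)-oct-2-en-1-yl]-4-[(triethylsilyl)oxy]-5-{[(trifluoromethanesulfonyl)oxy]methylidene}cyclopent-2-en-1-one; 19 methyl (5Z)-6-(tributylstannyl)hex-5-enoate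
Product: 20 methyl (5Z,7Z)-7-[(2R)-4-chloro-2-[(2Z)-oct-2-en-1-yl]-5-oxo-2-[(triethylsilyl)oxy]cyclopent-3-en-1-ylidene]hept-5-enoate
Conditions: Pd2(dba)3 (5 mol %), AsPh3 (20 mol %), CuI (10 mol %), NMP, rt, dark
Reagents that add atoms: none
Why: Stille cross-coupling in which oxidative addition of zerovalent palladium into the vinylogous acyl triflate, copper-assisted transmetalation from tin and reductive elimination all proceed with retention, so 7Z and 5Z are carried over under neutral conditions and the C–Cl bond is untouched.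

Step 13
Reactants: 20 methyl (5Z,7Z)-7-[(2R)-4-chloro-2-[(2Z)-oct-2-en-1-yl]-5-oxo-2-[(triethylsilyl)oxy]cyclopent-3-en-1-ylidene]hept-5-enoate
Product: 21 methyl (5Z,7Z)-7-[(2R)-4-chloro-2-hydroxy-2-[(2Z)-oct-2-en-1-yl]-5-oxocyclopent-3-en-1-ylidene]hept-5-enoate
Conditions: HF·pyridine, pyridine/THF, 0 °C → rt
Reagents that add atoms: none
Why: Buffered HF desilylation cleaves the tertiary silyl ether under non-basic conditions that spare the cross-conjugated chlorodienone, giving the target with the 12R centre unchanged.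

**Compound list**
1 | (4R)-4-[(tert-butyldimethylsilyl)oxy]cyclopent-2-en-1-one | O=C1C=C[C@H](O[Si](C)(C)C(C)(C)C)C1 | starting material
2 | 1-bromooct-2-yne | CCCCCC#CCBr | starting material
3 | octa-1,2-dien-3-ylzinc bromide (allenylzinc form of the oct-2-ynylzinc reagent; not isolated) | C=C=C(CCCCC)[Zn]Br | intermediate
4 | (1S,4R)-4-[(tert-butyldimethylsilyl)oxy]-1-(oct-2-yn-1-yl)cyclopent-2-en-1-ol (OH cis to OTBS) | CCCCCC#CC[C@@]1(O)C=C[C@H](O[Si](C)(C)C(C)(C)C)C1 | intermediate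
5 | (1S,4R)-4-[(tert-butyldimethylsilyl)oxy]-1-[(2Z)-oct-2-en-1-yl]cyclopent-2-en-1-ol | CCCCC/C=C\C[C@@]1(O)C=C[C@H](O[Si](C)(C)C(C)(C)C)C1 | intermediate
6 | (1S,4R)-1-[(2Z)-oct-2-en-1-yl]cyclopent-2-ene-1,4-diol (cis-diol) | CCCCC/C=C\C[C@@]1(O)C=C[C@H](O)C1 | intermediate
7 | (4S)-4-hydroxy-4-[(2Z)-oct-2-en-1-yl]cyclopent-2-en-1-one | CCCCC/C=C\C[C@@]1(O)C=CC(=O)C1 | intermediate
8 | (1S,4S,5R)-4-hydroxy-4-[(2Z)-oct-2-en-1-yl]-6-oxabicyclo[3.1.0]hexan-2-one (epoxide cis to OH) | CCCCC/C=C\C[C@@]1(O)[C@@H]2O[C@@H]2C(=O)C1 | intermediate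
9 | (2R,3S,4S)-2-chloro-3,4-dihydroxy-4-[(2Z)-oct-2-en-1-yl]cyclopentan-1-one (chlorohydrin; not isolated) | CCCCC/C=C\C[C@@]1(O)[C@H](O)[C@@H](Cl)C(=O)C1 | intermediate
10 | (4S)-2-chloro-4-hydroxy-4-[(2Z)-oct-2-en-1-yl]cyclopent-2-en-1-one | CCCCC/C=C\C[C@@]1(O)C=C(Cl)C(=O)C1 | intermediate
11 | (4S)-2-chloro-4-[(2Z)-oct-2-en-1-yl]-4-[(triethylsilyl)oxy]cyclopent-2-en-1-one | CCCCC/C=C\C[C@@]1(O[Si](CC)(CC)CC)C=C(Cl)C(=O)C1 | intermediate
12 | lithium cross-conjugated dienolate of 11 (O–Li on C1; C1=C5 and C2=C3; not isolated) | CCCCC/C=C\C[C@@]1(O[Si](CC)(CC)CC)C=C(Cl)C(O[Li])=C1 | intermediate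
13 | (4R,5Z)-2-chloro-5-(hydroxymethylidene)-4-[(2Z)-oct-2-en-1-yl]-4-[(triethylsilyl)oxy]cyclopent-2-en-1-one | CCCCC/C=C\C[C@@]1(O[Si](CC)(CC)CC)C=C(Cl)C(=O)/C1=C\O | intermediate
14 | lithium chelate (Z-enolate) of 13 (not isolated) | CCCCC/C=C\C[C@@]1(O[Si](CC)(CC)CC)C=C(Cl)C(=O)/C1=C\O[Li] | intermediate
15 | (4R,5Z)-2-chloro-4-[(2Z)-oct-2-en-1-yl]-4-[(triethylsilyl)oxy]-5-{[(trifluoromethanesulfonyl)oxy]methylidene}cyclopent-2-en-1-one | CCCCC/C=C\C[C@@]1(O[Si](CC)(CC)CC)C=C(Cl)C(=O)/C1=C\OS(=O)(=O)C(F)(F)F | intermediate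
16 | methyl hex-5-ynoate | C#CCCCC(=O)OC | starting material
17 | methyl 6-(tributylstannyl)hex-5-ynoate | CCCC[Sn](CCCC)(CCCC)C#CCCCC(=O)OC | intermediate
18 | methyl (5Z)-6-[chlorobis(cyclopentadienyl)zirconio]-6-(tributylstannyl)hex-5-enoate (Cp drawn σ-bonded; not isolated) | COC(=O)CCC/C=C(\[Sn](CCCC)(CCCC)CCCC)[Zr](Cl)(C1C=CC=C1)C1C=CC=C1 | intermediate
19 | methyl (5Z)-6-(tributylstannyl)hex-5-enoate | COC(=O)CCC/C=C\[Sn](CCCC)(CCCC)CCCC | intermediate
20 | methyl (5Z,7Z)-7-[(2R)-4-chloro-2-[(2Z)-oct-2-en-1-yl]-5-oxo-2-[(triethylsilyl)oxy]cyclopent-3-en-1-ylidene]hept-5-enoate | CCCCC/C=C\C[C@@]1(O[Si](CC)(CC)CC)C=C(Cl)C(=O)/C1=C\C=C/CCCC(=O)OC | intermediate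
21 | methyl (5Z,7Z)-7-[(2R)-4-chloro-2-hydroxy-2-[(2Z)-oct-2-en-1-yl]-5-oxocyclopent-3-en-1-ylidene]hept-5-enoate, i.e. methyl (5Z,7Z,12R,14Z)-10-chloro-12-hydroxy-9-oxoprosta-5,7,10,14-tetraen-1-oate | CCCCC/C=C\C[C@@]1(O)C=C(Cl)C(=O)/C1=C\C=C/CCCC(=O)OC | target

**Step count**
Total: 13 steps. Longest linear sequence: 11 steps (1 → 21 through steps 1–9, 12 and 13); steps 10 and 11 make stannane 19 from 16.

**Three steps most likely to fail**

Step 1. The γ-substituted propargyl/allenyl zinc reagent may give some allenyl carbinol, and the facial selectivity may be only moderate. The fallback sets out from 1 and comes back at 4. Unsubstituted allenylzinc bromide (from 3-bromoprop-1-yne and Zn dust in THF, which gives homopropargyl alcohols almost exclusively) is added to 1 at −78 → 0 °C to give (1S,4R)-4-[(tert-butyldimethylsilyl)oxy]-1-(prop-2-yn-1-yl)cyclopent-2-en-1-ol F1. Double deprotonation with n-BuLi (2.1 equiv, THF, −78 → 0 °C) gives the dilithium alkoxide acetylide F2, which is C-alkylated with 1-iodopentane (DMPU, 0 °C → rt; aq. NH4Cl) to rejoin the route at 4.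

Step 9. Triflation could occur at the ring oxygen or give the E-triflate, and the vinylogous acyl triflate is very electrophilic.

Step 12. The (Z)-alkenylstannane may transmetalate slowly, or Z/E leakage may occur through the β-acyl alkenylpalladium intermediate. The fallback sets out from 15 and comes back at 20. The alkynylstannane 17 (the fastest-transferring stannane class) is coupled with 15 under the same neutral Pd2(dba)3/AsPh3/CuI conditions to give methyl (7Z)-7-[(2R)-4-chloro-2-[(2Z)-oct-2-en-1-yl]-5-oxo-2-[(triethylsilyl)oxy]cyclopent-3-en-1-ylidene]hept-5-ynoate F3. Its conjugated alkyne is then cis-semireduced (H2, Pd/CaCO3 poisoned with Pb(OAc)2, quinoline; or Zn activated with Cu(OAc)2 and AgNO3 in aq. MeOH) to 20.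

Further compounds
F1 | step 1 | (1S,4R)-4-[(tert-butyldimethylsilyl)oxy]-1-(prop-2-yn-1-yl)cyclopent-2-en-1-ol | C#CC[C@@]1(O)C=C[C@H](O[Si](C)(C)C(C)(C)C)C1
F2 | step 1 | dilithium alkoxide acetylide of F1 | [Li]C#CC[C@@]1(O[Li])C=C[C@H](O[Si](C)(C)C(C)(C)C)C1
F3 | step 12 | methyl (7Z)-7-[(2R)-4-chloro-2-[(2Z)-oct-2-en-1-yl]-5-oxo-2-[(triethylsilyl)oxy]cyclopent-3-en-1-ylidene]hept-5-ynoate | CCCCC/C=C\C[C@@]1(O[Si](CC)(CC)CC)C=C(Cl)C(=O)/C1=C\C#CCCCC(=O)OC
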